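The runs stem from a simulated flask with constants of no real substance; scatter was added.

Tuesday's flask held 22.7% of its charge as target from 50.0 s on, and Wednesday's held far less, a mean of 0.571%. That mean is a reading with a scatter of 1.5 percentage points on each point, so it is rough.

| flask | substrate | remark | time |
|---|---|---|---|
| Tuesday's | 0.0056 M | run made earlier |  |
| Wednesday's | 0.18 M | run made earlier |  |
| alder | 0.010 M |  | 4.0 min |
| maple | 0.030 M |  | 4.0 min |
| oak | 0.10 M |  | 4.0 min |
| larch | 0.25 M |  | 4.0 min |

| Tuesday's: time / s | Tuesday's: target / % | Wednesday's: time / s | Wednesday's: target / % |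
|---|---|---|---|
| 10.0 | 6 | 10.0 | 0 |
| 15.0 | 10 | 20.0 | 0 |
| 20.0 | 14 | 30.0 | 2 |
| 30.0 | 18 | 50.0 | 0 |
| 50.0 | 20 | 80.0 | 0 |
| 80.0 | 25 | 90.0 | 0 |
| 120 | 23 | 120 | 2 |

(standard deviation of a reading: 1.5 percentage points)

- percent here means substrate units held: one side product counts as two
- candidate steps: substrate -> target; substrate + target -> side product; substrate <-> dormant form; target <-> isomer of the product
- "hardly changes" means that all values lie within two and a half points (for a concentration: within two and a half percent of the largest)

1. [target] at the end for alder, maple, oak, larch, in this order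
2. the shape of the row from first to last (rises all the way / rises, then falls / hardly changes / falls, then rises / falls all the way)

My bench rule was simple: a recipe keeps its percent when the charge c changes. So target should equal s·c, with s the share read on Tuesday. I took target as steady by 4.0 min, though the readings stop at 120 s.

The rule broke between the two runs. The charge grew 32.1-fold, but the share shrank 39.8-fold.

For high charges I drew a falling line through Wednesday's reading, with target inversely proportional to c. That slope was my guess, and two runs cannot test it. I defined the crossing charge c× as the charge at which the constant-share line meets the falling line: 0.0286 M. It lay close to maple's charge. I took the lower line in each flask and expected the row to rise, then fall, with maple somewhat below its figure.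

| flask | c | s·c | falling line |
|---|---|---|---|
| alder | 0.010 M | 0.00227 M | 0.0185 M |
| maple | 0.030 M | 0.00681 M | 0.00617 M |
| oak | 0.10 M | 0.0227 M | 0.00185 M |
| larch | 0.25 M | 0.0568 M | 7.41 × 10⁻⁴ M |

The forecast read the two runs as “a similar concentration, not a similar percentage” and gave 0.00147 M, 0.0015 M, 0.0015 M and 0.0015 M, a row that hardly changes.

The flasks gave 0.00205 M, 0.00328 M, 0.00202 M and 7.06 × 10⁻⁴ M, and the row rises, then falls.

    substrate → target, rate k1*[substrate]/(1 + ([substrate]/sat1)) (9.67 mM, k = 0.0153 s⁻¹)
    substrate + target → side product (k = 1.68 L mol⁻¹ s⁻¹)
    substrate ⇌ dormant form (K = 0.630, k = 0.0173 s⁻¹)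
    target ⇌ isomer of the product (K = 2.10, k = 0.0189 s⁻¹)

Without the rate of substrate + target to side product, the row rises all the way. Above c×, I took the level s·c× and scaled it down by c×/c. For oak that gave 0.00186 M against 0.00202 M. For larch it gave 7.41 × 10⁻⁴ M against 7.06 × 10⁻⁴ M.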